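The data stem from a simulated flask for substances that don't exist; noise was put on by code.

Try counting time at full charge, not on the clock, in the two flasks below that take a reagent slowly; this is a rule of thumb, to be tested.

| flask | E | X | remark | time |
|---|---|---|---|---|
| green | 27 mM | 54 mM | run made earlier |  |
| blue | 27 mM | 76 mM | run made earlier |  |
| violet | 27 mM | 120 mM | run made earlier |  |
| red | 14 mM | 54 mM | run made earlier |  |
| beta | 27 mM | 54.0 mM (fed, over 8.0 min) | all else is in the flask from the start; the feed brings no volume worth counting | 12 min |
| theta | 27 mM | 54.0 mM | everything together at the start | 12 min |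
| alpha | 27 mM (fed, over 8.0 min) | 54.0 mM | all else is in the flask from the start; the feed brings no volume worth counting | 12 min |

- green (time / min: D / %, J / %): 1.00: 0, 0.4; 2.00: 0, 1.6; 3.00: 2.2, 0.7; 6.00: 2.0, 3.5; 12.0: 11.2, 19.7
- blue (time / min: D / %, J / %): 1.00: 0, 0; 3.00: 0, 0; 6.00: 4.1, 11.8; 8.00: 13.6, 29.2; 12.0: 19.4, 42.3
- violet (time / min: D / %, J / %): 1.00: 0, 0; 2.00: 0, 0; 3.00: 1.9, 6.0; 6.00: 13.8, 54.0; 12.0: 16.9, 62.2
- red (time / min: D / %, J / %): 1.00: 0, 0; 2.00: 0.5, 1.1; 3.00: 1.3, 0.3; 6.00: 0.4, 2.0; 12.0: 1.0, 2.7

(standard deviation of a reading: 1 percentage point)

- a species is counted by the E in it: one D counts as two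
- the numbers in the tables scatter by 1 percentage point (one standard deviation)

- the flask that comes out highest in amount of D, in percent of the E charged; "all alike" if 1.5 percentage points covers them all (beta / theta / alpha / all alike)
- amount of D at the end, in percent of the E charged, beta
- amount of D at the end, in percent of the E charged, theta
- amount of D at the end, in percent of the E charged, alpha

Start from green, since theta carries the same charges: expect D near 11.2% in theta. Then read the growth. In green, J plus D goes from 5.50% of the E charged at 6.00 min to 30.9% at 12.0 min, after a lag (induction period). That reads as a growth rate of 0.288 /min.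

Now replace the feed's ramp by its mean. The fraction fed averages half the charge over 8.0 min. So beta and alpha each get 8.00 min of full-charge time: the clock time less half the feed time. Scale green's D back by that shift, and my reckoning gives 3.54% of the E charged for both fed flasks.

Test the border. The feed lasts 1.33 times the 6.00 min at which green has barely risen, so in beta and alpha the feed runs on into that lag. The shift itself is worth a factor 3.16, so hold the estimate loosely.

The forecast names theta highest, with 3.5% in beta, 11% in theta and 2.5% in alpha. It differs from my reckoning on alpha, which it sets lower: “E stays low, so seeding is weaker”.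

    E ⇌ Q (K = 17.0, k = 0.00110 /s)
    E + X + G → J + 2 G (k = 11.0 /M²/s)
    E + X → J + G (k = 7.10 × 10⁻⁵ /M/s)
    E + J → D (k = 0.160 /M/s)

Highest stands theta, with D at 12.2%, against 3.14% in alpha and 1.10% in beta, and the forecast's three figures lie within tolerance. Alpha lands 0.4 percentage points from the full-charge estimate, but beta at 12 min holds 1.10% of D, close to the 1.11% that theta holds at 6.00 min, so the full-charge time of 8.00 min overstates beta. Read beta later, at 20 min: its full-charge time is 16.0 min, longer than theta's 12 min, yet its D is 8.37%, less than theta's 12.2%.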